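Assumption: the target is the meso all-cis isomer that its SMILES encodes, so only relative configuration has to be controlled; intermediates 15 and 16 are racemic and lose their chirality when the ester becomes the second hydroxymethyl group.

## Analysis of the target

Target 17 is a single tetrahydrofuran ring (O1, C2 to C5) with 4-hydroxy-3,5-dimethoxyphenyl groups at C2 and C5 and hydroxymethyl groups at C3 and C4. All four ring carbons are stereocentres and all four substituents sit on one face, which makes the molecule meso (2R,3R,4S,5S). This all-cis isomer is the most crowded diastereomer, so it has to be set under kinetic control and must not be exposed to equilibrating conditions afterwards. The sensitive groups are the two free phenols, which are easily oxidised, and the benzylic C2–O1 and C5–O1 bonds para to those phenols, which can ionise to quinone methides in acid and so epimerise. The cis-1,4-diol can also cyclodehydrate under acid. The difficulty is therefore the combination of four contiguous cis centres with electron-rich arenes that tolerate neither oxidants nor acid once unmasked. The strategy rests on two features. First, C3 and C4 are both donor carbons in simple precursors: C3 is alpha to the carboxyl-level carbon that becomes its CH2OH, and C4 is the beta carbon of an aryl alkyne whose aryl-bearing carbon becomes C5, so the C3–C4 bond calls for a one-electron oxidation. Second, the ring O1/C2–C5 has no stereocentre at the furan oxidation level, so addition of hydrogen to one face can set all four centres at once.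

## Retrosynthetic reasoning

17 from 16. No skeletal bond is cut. Both hydroxymethyl groups and both phenols of 17 are traced to acyl-level groups in 16: a methyl ester on C3, a pivaloyloxymethyl group on C4 and two aryl pivalates. One hydride reduction then has to reduce the ester and cleave all three pivalates. The gain is that the phenols stay masked by groups that survive oxidation and hydrogenation, and that C3 carries the ester the ring construction needs. The forward step has to keep the configuration at C3, which is alpha to the ester, and has to end with a near-neutral work-up.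

16 from 14. The four C–H bonds at C2 to C5 are removed, which leads back to furan 14 without any stereocentre. Building four cis centres one at a time would work against the thermodynamic preference at each step, whereas syn delivery of hydrogen to one face of a flat ring gives exactly the all-cis pattern. The forward hydrogenation has to add both equivalents from the same face, passing through dihydrofuran 15, without cleaving benzylic C–O bonds or saturating the arenes.

14 from 8 and 13. The C3–C4 and O1–C5 bonds are cut. This divides the furan into two halves of equal size, each with one aryl ring: keto ester 8 supplies C2, C3, O1 and the ester carbon, and alkyne 13 supplies C4, C5 and the CH2O carbon. A polar construction of the C3–C4 bond would need an alpha-halo ketone with a beta-acyloxy group, which would eliminate. Because both carbons are donors, the bond is made by oxidising 8 to its alpha radical. The forward reaction has to add that radical to the alkyne carbon remote from the aryl group, close the ring through oxygen and leave the arenes unoxidised, which is why both phenols are pivalates.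

8 from 4 and 5, and 4 from 1 and 2. The bond between the ketone carbon and the alpha carbon of 8 is cut, giving acid chloride 6 (from acid 4) and malonate half-ester salt 5. Acylation followed by decarboxylation of 7 runs under mild amine-base conditions that do not touch the aryl pivalate. Acid 4 comes from syringic acid 1 and pivaloyl chloride 2 through mixed anhydride 3.

13 from 12 and 2, 12 from 10 and 11, and 10 from 9 and 2. The aryl–alkyne bond is cut, which leads to aryl bromide 10 and propargyl alcohol 11 for a palladium/copper alkynylation. The phenol of 9 is pivaloylated first because a free phenoxide para to bromine would slow oxidative addition. The propargylic hydroxyl of 12 is pivaloylated last so that it plays no part in the oxidative step.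

## Alternatives that were turned down

Alternative 1: Both arenes are dismantled and the all-cis core is traced to an oxanorbornene template whose bicyclic frame fixes the four cis relationships.
- Key step: the dianion of 3-(benzyloxy)pentane-2,4-dione A3 is acylated at its terminal carbon by each amide group of the all-cis bis(N-methoxy-N-methylamide) A2. Each triketone chain then closes by aldol condensation and dehydration to a 4-benzyloxy-3,5-dihydroxyphenyl ring, giving A1. Four O-methylations and removal of four benzyl groups would follow.
- For: the relative configuration is locked by a rigid bicycle before any aryl group exists and does not depend on the facial course of a late hydrogenation. On this point it is stronger than the chosen route.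
- Against: C2 and C5 are alpha to carbonyl groups throughout the strongly basic acylation and aldol stage, and epimerisation there would destroy the all-cis isomer. Two arenes that can be bought have to be built. The final debenzylation takes place next to two benzylic ring C–O bonds. The sequence is roughly twice as long.
- Comparison: the chosen route starts from ready-made arenes, is convergent, takes eight steps and has no stereocentre at risk until its second-to-last step.

Alternative 2: The C2–aryl and C5–aryl bonds are cut; the ring is kept as bis-acetal A5 with cis hydroxymethyl groups and both aryl groups come from triarylalane A6.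
- Key step: on heating, each hydroxymethyl oxygen of A5 binds aluminium, the Lewis-acidic centre ionises the neighbouring acetal carbon, and an aryl group is passed to it on the face of the tether. This would give A4, and hydrogenolysis of two aryl benzyl ethers would finish.
- For: it is the shortest plan, works in two directions at once and uses the mirror symmetry of the target, which the chosen route does not. The tether addresses the all-cis problem directly. On step count and symmetry it is stronger.
- Against: tethered aryl transfer from an aluminium alkoxide to a cyclic bis-acetal is not an established reaction type. The new 2-aryl ether bonds, with electron-rich aryl groups, can ionise again under the same hot Lewis-acidic conditions and drift to the trans isomers. Each aluminium carries three aryl groups and passes on one. The last hydrogenolysis again threatens the benzylic ring bonds.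
- Comparison: the chosen route uses known reaction types at every stage and sets the stereocentres in a neutral hydrogenation that cannot equilibrate benzylic centres.

Alternative 3: The O1–C2 bond and the bond from C3 to its carboxyl carbon are cut, leading to alkynol A8 with the C4 and C5 centres already in place.
- Key step: under palladium-catalysed oxidative methoxycarbonylation the hydroxyl adds 5-endo to the aryl-bearing alkyne carbon and the vinylpalladium is carbonylated to the methyl ester, giving A7. Hydrogenation of the remaining double bond, debenzylation and ester reduction would follow.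
- For: the ring closure is a catalytic two-electron process whose regiochemistry is enforced by the tether, with no stoichiometric oxidant, and only one double bond is left to reduce. On regiochemical certainty and metal economy it is stronger.
- Against: A8 needs a diastereoselective C4–C5 bond formation, a stereochemical problem the chosen route does not have. Oxidative carbonylation of homopropargylic alcohols can divert to lactones. The last two centres still depend on hydrogenating a tetrasubstituted beta-alkoxy acrylate from one face; A7 is the benzyl analogue of 15, so this hurdle is not avoided. The three benzyl ethers need palladium for cleavage, which also attacks the benzylic ring C–O bonds.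
- Comparison: the chosen route makes both fragments in two or three steps without stereochemistry, sets all four centres in one operation and carries pivalates that are inert to hydrogenation.

Key step: step 6

## Route

Step 1
Reactants: 1 syringic acid; 2 pivaloyl chloride
Product: 4 3,5-dimethoxy-4-(pivaloyloxy)benzoic acid, via mixed pivalic anhydride 3 (not isolated)
Conditions: 2 (2.5 equiv), pyridine, DMAP (cat.), 0 °C → rt; then H2O, rt; 1 M HCl work-up
Reagents that add atoms: pivaloyl chloride (2), CC(C)(C)C(=O)Cl; water, O
Why: DMAP-catalysed O-acylation esterifies the hindered phenol and also converts the carboxyl group into mixed anhydride 3. Water and pyridine hydrolyse 3 at the less hindered aroyl carbonyl during the quench, while the aryl pivalate, shielded by the tert-butyl group and two ortho-methoxy groups, stays.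

Step 2
Reactants: 4 3,5-dimethoxy-4-(pivaloyloxy)benzoic acid; 5 potassium methyl malonate
Product: 8 methyl 3-[3,5-dimethoxy-4-(pivaloyloxy)phenyl]-3-oxopropanoate, via acid chloride 6 (not isolated), via aroylmalonate half ester 7 (not isolated)
Conditions: (COCl)2, DMF (cat.), CH2Cl2, 0 °C → rt, evaporate; then 5, MgCl2, Et3N, MeCN, 0 °C → rt; 1 M HCl
Reagents that add atoms: potassium methyl malonate (5), COC(=O)CC(=O)[O-].[K+]
Why: Oxalyl chloride with catalytic DMF gives acid chloride 6; the magnesium enolate of the malonate half ester is C-acylated by it, and acidification decarboxylates 7 to the beta-keto ester (malonate half-ester acylation with decarboxylation). No alkoxide is present, so the aryl pivalate is not cleaved.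

Step 3
Reactants: 9 4-bromo-2,6-dimethoxyphenol; 2 pivaloyl chloride
Product: 10 4-bromo-2,6-dimethoxyphenyl pivalate
Conditions: 2, Et3N, DMAP (cat.), CH2Cl2, 0 °C → rt
Reagents that add atoms: pivaloyl chloride (2), CC(C)(C)C(=O)Cl
Why: DMAP-catalysed acylation of the hindered phenol. The pivalate removes the phenoxide that would deactivate the bromide in the coupling and masks the phenol against the later oxidant.

Step 4
Reactants: 10 4-bromo-2,6-dimethoxyphenyl pivalate; 11 prop-2-yn-1-ol
Product: 12 4-(3-hydroxyprop-1-yn-1-yl)-2,6-dimethoxyphenyl pivalate
Conditions: 11 (1.5 equiv), Pd(PPh3)2Cl2 (3 mol%), CuI (5 mol%), Et3N/THF, 65 °C, argon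
Reagents that add atoms: prop-2-yn-1-ol (11), C#CCO
Why: Sonogashira coupling: the aryl bromide, which carries meta-methoxy and para-acyloxy groups instead of a phenoxide, adds oxidatively to zerovalent palladium, the copper acetylide of 11 transmetalates, and reductive elimination forms the aryl–alkyne bond. The tertiary amine does not cleave the hindered pivalate.

Step 5
Reactants: 12 4-(3-hydroxyprop-1-yn-1-yl)-2,6-dimethoxyphenyl pivalate; 2 pivaloyl chloride
Product: 13 3-[3,5-dimethoxy-4-(pivaloyloxy)phenyl]prop-2-yn-1-yl pivalate
Conditions: 2, pyridine, DMAP (cat.), CH2Cl2, 0 °C → rt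
Reagents that add atoms: pivaloyl chloride (2), CC(C)(C)C(=O)Cl
Why: Acylation of an unhindered primary propargylic alcohol. The ester keeps the hydroxyl from being oxidised by trivalent manganese and from adding to the vinyl intermediate of the next step.

Step 6
Reactants: 8 methyl 3-[3,5-dimethoxy-4-(pivaloyloxy)phenyl]-3-oxopropanoate; 13 3-[3,5-dimethoxy-4-(pivaloyloxy)phenyl]prop-2-yn-1-yl pivalate
Product: 14 methyl 2,5-bis[3,5-dimethoxy-4-(pivaloyloxy)phenyl]-4-(pivaloyloxymethyl)furan-3-carboxylate
Conditions: Mn(OAc)3·2H2O (2.5 equiv), 13 (1.5 equiv), degassed AcOH, 80 °C, argon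
Reagents that add atoms: none
Why: Mn(OAc)3 binds keto ester 8 as its enolate and oxidises it by inner-sphere electron transfer to an electrophilic alpha-carbon radical, trivalent manganese becoming divalent. The radical adds to the alkyne carbon of 13 that carries the pivaloyloxymethyl group (new C3–C4 bond), because only this direction gives the linear vinyl radical at C5 that is delocalised into its aryl ring. The ketone oxygen then bonds to C5 (new O1–C5 bond), either by direct radical attack or after a second equivalent of Mn(OAc)3 has oxidised the vinyl radical to the aryl-stabilised vinyl cation; loss of one more electron and of the C3 proton aromatises the ring. The closest known reaction type is the oxidative [3+2] annulation of 1,3-dicarbonyl compounds with alkenes and alkynes by Mn(OAc)3 or (NH4)2Ce(NO3)6, which gives dihydrofurans and furans. The one ring closes in a 5-endo mode at a digonal carbon: O1 attacks C5 of the C4=C5 unit, and both carbons of that unit end up in the ring. No stereocentre is formed. The step needs regiocontrol, capture of the vinyl intermediate by oxygen and not by the arene, and cross-coupling over self-coupling: the aryl group on the alkyne secures the first, the planar 1,3-dicarbonyl unit holds the oxygen next to C5 while the ortho carbons of the aroyl ring are flanked by methoxy groups, and the excess of 13 suppresses dimerisation of 8. The pivalates keep both phenols from being oxidised by trivalent manganese.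

Step 7
Reactants: 14 methyl 2,5-bis[3,5-dimethoxy-4-(pivaloyloxy)phenyl]-4-(pivaloyloxymethyl)furan-3-carboxylate
Product: 16 methyl all-cis-2,5-bis[3,5-dimethoxy-4-(pivaloyloxy)phenyl]-4-(pivaloyloxymethyl)tetrahydrofuran-3-carboxylate (racemic; 2RS,3SR,4SR,5SR), via cis-4,5-dihydrofuran ester 15 (not isolated)
Conditions: H2 (50 bar), 5% Rh/Al2O3, EtOAc, 40 °C
Reagents that add atoms: none
Why: Heterogeneous hydrogenation of a furan: the flat ring lies on the rhodium surface and should receive all four hydrogens from that face, which places the four substituents on the opposite face (all-cis). If 15 leaves the surface after addition across C4=C5, its C4 and C5 substituents block the other face, so the remaining C2=C3 bond is reduced from the same side. Rhodium is chosen because it cleaves benzylic and allylic C–O bonds and shifts double bonds less readily than palladium, and the pivalates are inert.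

Step 8
Reactants: 16 methyl all-cis-2,5-bis[3,5-dimethoxy-4-(pivaloyloxy)phenyl]-4-(pivaloyloxymethyl)tetrahydrofuran-3-carboxylate
Product: 17 [(2R,3R,4S,5S)-2,5-bis(4-hydroxy-3,5-dimethoxyphenyl)tetrahydrofuran-3,4-diyl]dimethanol (meso; all-cis)
Conditions: LiAlH4 (excess), THF, −20 °C → rt; aqueous potassium sodium tartrate/NH4Cl work-up at about pH 7
Reagents that add atoms: none
Why: Ester reduction by LiAlH4: the methyl ester becomes the C3 hydroxymethyl group and the three pivalates are cleaved reductively to the primary alcohol and the two phenols. Hydride addition to the unhindered methyl ester at low temperature should outrun enolisation, so C3 keeps its configuration, and the near-neutral work-up avoids quinone-methide ionisation at C2 and C5.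

## Compound list

1 | syringic acid (4-hydroxy-3,5-dimethoxybenzoic acid) | COc1cc(C(=O)O)cc(OC)c1O | starting material
2 | pivaloyl chloride | CC(C)(C)C(=O)Cl | starting material
3 | 3,5-dimethoxy-4-(pivaloyloxy)benzoic pivalic anhydride | COc1cc(C(=O)OC(=O)C(C)(C)C)cc(OC)c1OC(=O)C(C)(C)C | intermediate (not isolated)
4 | 3,5-dimethoxy-4-(pivaloyloxy)benzoic acid | COc1cc(C(=O)O)cc(OC)c1OC(=O)C(C)(C)C | intermediate
5 | potassium methyl malonate (potassium 3-methoxy-3-oxopropanoate) | COC(=O)CC(=O)[O-].[K+] | starting material
6 | 3,5-dimethoxy-4-(pivaloyloxy)benzoyl chloride | COc1cc(C(=O)Cl)cc(OC)c1OC(=O)C(C)(C)C | intermediate (not isolated)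
7 | 2-[3,5-dimethoxy-4-(pivaloyloxy)benzoyl]-3-methoxy-3-oxopropanoic acid (magnesium salt in the flask) | COC(=O)C(C(=O)O)C(=O)c1cc(OC)c(OC(=O)C(C)(C)C)c(OC)c1 | intermediate (not isolated)
8 | methyl 3-[3,5-dimethoxy-4-(pivaloyloxy)phenyl]-3-oxopropanoate | COC(=O)CC(=O)c1cc(OC)c(OC(=O)C(C)(C)C)c(OC)c1 | intermediate
9 | 4-bromo-2,6-dimethoxyphenol | COc1cc(Br)cc(OC)c1O | starting material
10 | 4-bromo-2,6-dimethoxyphenyl pivalate | COc1cc(Br)cc(OC)c1OC(=O)C(C)(C)C | intermediate
11 | prop-2-yn-1-ol | C#CCO | starting material
12 | 4-(3-hydroxyprop-1-yn-1-yl)-2,6-dimethoxyphenyl pivalate | COc1cc(C#CCO)cc(OC)c1OC(=O)C(C)(C)C | intermediate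
13 | 3-[3,5-dimethoxy-4-(pivaloyloxy)phenyl]prop-2-yn-1-yl pivalate | CC(C)(C)C(=O)OCC#Cc1cc(OC)c(OC(=O)C(C)(C)C)c(OC)c1 | intermediate
14 | methyl 2,5-bis[3,5-dimethoxy-4-(pivaloyloxy)phenyl]-4-(pivaloyloxymethyl)furan-3-carboxylate | COC(=O)c1c(-c2cc(OC)c(OC(=O)C(C)(C)C)c(OC)c2)oc(-c2cc(OC)c(OC(=O)C(C)(C)C)c(OC)c2)c1COC(=O)C(C)(C)C | intermediate
15 | methyl cis-2,5-bis[3,5-dimethoxy-4-(pivaloyloxy)phenyl]-4-(pivaloyloxymethyl)-4,5-dihydrofuran-3-carboxylate (racemic; one enantiomer drawn) | COC(=O)C1=C(c2cc(OC)c(OC(=O)C(C)(C)C)c(OC)c2)O[C@@H](c2cc(OC)c(OC(=O)C(C)(C)C)c(OC)c2)[C@H]1COC(=O)C(C)(C)C | intermediate (not isolated)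
16 | methyl all-cis-2,5-bis[3,5-dimethoxy-4-(pivaloyloxy)phenyl]-4-(pivaloyloxymethyl)tetrahydrofuran-3-carboxylate (racemic; one enantiomer drawn) | COc1cc([C@H]2O[C@@H](c3cc(OC)c(OC(=O)C(C)(C)C)c(OC)c3)[C@@H](COC(=O)C(C)(C)C)[C@H]2C(=O)OC)cc(OC)c1OC(=O)C(C)(C)C | intermediate
17 | [(2R,3R,4S,5S)-2,5-bis(4-hydroxy-3,5-dimethoxyphenyl)tetrahydrofuran-3,4-diyl]dimethanol (meso, all-cis) | COc1cc([C@H]2O[C@@H](c3cc(OC)c(O)c(OC)c3)[C@@H](CO)[C@H]2CO)cc(OC)c1O | target

## Step count and risks

Total: 8 steps. Longest linear sequence: 6 steps (9 → 10 → 12 → 13 → 14 → 16 → 17; steps 3 to 8). The keto ester branch (steps 1 and 2) joins at step 6.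

Least certain steps:

Step 6 (key step). Three processes are most likely to go wrong:
- hydrogen-atom abstraction from the solvent by the vinyl radical before ring closure;
- closure of the vinyl intermediate onto an ortho carbon of the aroyl ring in place of the ketone oxygen;
- oxidative self-coupling of 8.

All three follow from the high energy of the vinyl radical and from the fact that enolisation of 8 does not depend on the alkyne. The fallback forms the C3–C4 bond by two-electron chemistry and uses the symmetry of the target. It sets out from 8: deprotonation with NaH in THF and treatment with half an equivalent of iodine (alpha-iodination, then alkylation of a second enolate) should give dimethyl 2,3-bis[3,5-dimethoxy-4-(pivaloyloxy)benzoyl]butanedioate F1. Catalytic TsOH in refluxing toluene with removal of water should close it (Paal–Knorr) to dimethyl 2,5-bis[3,5-dimethoxy-4-(pivaloyloxy)phenyl]furan-3,4-dicarboxylate F2. Hydrogenation over Rh/Al2O3 should give the all-cis diester F3, and LiAlH4 in THF reduces both esters and removes both pivalates, which brings the route back at 17. Alkyne 13 is not needed on this path.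

Step 7. The hydrogenation may stall at 15, whose remaining double bond is a tetrasubstituted beta-alkoxy acrylate. Other possible failures are hydrogenolysis of the benzylic C–O bonds or of the CH2–O bond at C4 while it is still allylic, saturation of an arene, or migration of the double bond in 15 with loss of the cis relationship. The fallback removes the ester before the ring is saturated, so that the substrate is an ordinary electron-rich 3,4-dialkyl-2,5-diarylfuran. It sets out from 14: LiAlH4 in THF should give [2,5-bis(4-hydroxy-3,5-dimethoxyphenyl)furan-3,4-diyl]dimethanol F4, which is handled under argon and acylated at once with 2, pyridine and DMAP to the tetrapivalate F5. Hydrogenation over Rh/Al2O3 should give the all-cis tetrapivalate F6, and LiAlH4 cleaves the four pivalates, coming back at 17.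

Step 8. The aluminium alkoxides formed during the reduction may epimerise C3 before the ester is consumed, or open the ring by beta-elimination of O1. The hindered pivalates may be cleaved incompletely, and a work-up that drifts acidic may ionise the benzylic ethers. The fallback separates the two tasks. It sets out from 16: LiBH4 in THF at 0 °C → rt should reduce only the methyl ester and give the primary alcohol {all-cis-4-(hydroxymethyl)-2,5-bis[3,5-dimethoxy-4-(pivaloyloxy)phenyl]tetrahydrofuran-3-yl}methyl pivalate F7. Once no enolisable centre is left, transesterification with NaOMe in MeOH at rt removes the three pivalates, and neutralisation with NH4Cl brings the route back at 17.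

Step 4. Oxidative addition of the bromide may be slow at a temperature the pivalate tolerates, and the oxidative homocoupling of 11 then takes over. The fallback changes the electrophile. It sets out from 10: copper-catalysed halogen exchange (NaI, CuI, trans-N,N'-dimethylcyclohexane-1,2-diamine, dioxane, 110 °C) should give 4-iodo-2,6-dimethoxyphenyl pivalate F8, which couples with 11 at room temperature under Pd(PPh3)2Cl2/CuI in Et3N/THF and comes back at 12.

## Further compounds

F1 | step 6 | dimethyl 2,3-bis[3,5-dimethoxy-4-(pivaloyloxy)benzoyl]butanedioate (mixture of diastereomers) | COC(=O)C(C(=O)c1cc(OC)c(OC(=O)C(C)(C)C)c(OC)c1)C(C(=O)OC)C(=O)c1cc(OC)c(OC(=O)C(C)(C)C)c(OC)c1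
F2 | step 6 | dimethyl 2,5-bis[3,5-dimethoxy-4-(pivaloyloxy)phenyl]furan-3,4-dicarboxylate | COC(=O)c1c(-c2cc(OC)c(OC(=O)C(C)(C)C)c(OC)c2)oc(-c2cc(OC)c(OC(=O)C(C)(C)C)c(OC)c2)c1C(=O)OC
F3 | step 6 | dimethyl all-cis-2,5-bis[3,5-dimethoxy-4-(pivaloyloxy)phenyl]tetrahydrofuran-3,4-dicarboxylate (meso) | COc1cc([C@H]2O[C@@H](c3cc(OC)c(OC(=O)C(C)(C)C)c(OC)c3)[C@@H](C(=O)OC)[C@H]2C(=O)OC)cc(OC)c1OC(=O)C(C)(C)C
F4 | step 7 | [2,5-bis(4-hydroxy-3,5-dimethoxyphenyl)furan-3,4-diyl]dimethanol | COc1cc(-c2oc(-c3cc(OC)c(O)c(OC)c3)c(CO)c2CO)cc(OC)c1O
F5 | step 7 | {2,5-bis[3,5-dimethoxy-4-(pivaloyloxy)phenyl]furan-3,4-diyl}bis(methylene) dipivalate | COc1cc(-c2oc(-c3cc(OC)c(OC(=O)C(C)(C)C)c(OC)c3)c(COC(=O)C(C)(C)C)c2COC(=O)C(C)(C)C)cc(OC)c1OC(=O)C(C)(C)C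
F6 | step 7 | {all-cis-2,5-bis[3,5-dimethoxy-4-(pivaloyloxy)phenyl]tetrahydrofuran-3,4-diyl}bis(methylene) dipivalate (meso) | COc1cc([C@H]2O[C@@H](c3cc(OC)c(OC(=O)C(C)(C)C)c(OC)c3)[C@@H](COC(=O)C(C)(C)C)[C@H]2COC(=O)C(C)(C)C)cc(OC)c1OC(=O)C(C)(C)C
F7 | step 8 | {all-cis-4-(hydroxymethyl)-2,5-bis[3,5-dimethoxy-4-(pivaloyloxy)phenyl]tetrahydrofuran-3-yl}methyl pivalate (racemic; one enantiomer drawn) | COc1cc([C@H]2O[C@@H](c3cc(OC)c(OC(=O)C(C)(C)C)c(OC)c3)[C@@H](COC(=O)C(C)(C)C)[C@H]2CO)cc(OC)c1OC(=O)C(C)(C)C
F8 | step 4 | 4-iodo-2,6-dimethoxyphenyl pivalate | COc1cc(I)cc(OC)c1OC(=O)C(C)(C)C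
A1 | alternative 1 | all-cis 3,4-bis(benzyloxymethyl)-2,5-bis(4-benzyloxy-3,5-dihydroxyphenyl)tetrahydrofuran | Oc1cc([C@H]2O[C@@H](c3cc(O)c(OCc4ccccc4)c(O)c3)[C@@H](COCc3ccccc3)[C@H]2COCc2ccccc2)cc(O)c1OCc1ccccc1
A2 | alternative 1 | all-cis 3,4-bis(benzyloxymethyl)-N2,N5-dimethoxy-N2,N5-dimethyltetrahydrofuran-2,5-dicarboxamide | CON(C)C(=O)[C@H]1O[C@@H](C(=O)N(C)OC)[C@@H](COCc2ccccc2)[C@H]1COCc1ccccc1
A3 | alternative 1 | 3-(benzyloxy)pentane-2,4-dione | CC(=O)C(OCc1ccccc1)C(C)=O
A4 | alternative 2 | all-cis [2,5-bis(4-benzyloxy-3,5-dimethoxyphenyl)tetrahydrofuran-3,4-diyl]dimethanol | COc1cc([C@H]2O[C@@H](c3cc(OC)c(OCc4ccccc4)c(OC)c3)[C@@H](CO)[C@H]2CO)cc(OC)c1OCc1ccccc1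
A5 | alternative 2 | cis-3,4-bis(hydroxymethyl)-2,5-dimethoxytetrahydrofuran (acetal centres undefined) | COC1OC(OC)[C@@H](CO)[C@H]1CO
A6 | alternative 2 | tris(4-benzyloxy-3,5-dimethoxyphenyl)aluminium | COc1cc([Al](c2cc(OC)c(OCc3ccccc3)c(OC)c2)c2cc(OC)c(OCc3ccccc3)c(OC)c2)cc(OC)c1OCc1ccccc1
A7 | alternative 3 | methyl 4,5-cis-4-(benzyloxymethyl)-2,5-bis(4-benzyloxy-3,5-dimethoxyphenyl)-4,5-dihydrofuran-3-carboxylate | COC(=O)C1=C(c2cc(OC)c(OCc3ccccc3)c(OC)c2)O[C@@H](c2cc(OC)c(OCc3ccccc3)c(OC)c2)[C@H]1COCc1ccccc1
A8 | alternative 3 | (1RS,2RS)-2-(benzyloxymethyl)-1,4-bis(4-benzyloxy-3,5-dimethoxyphenyl)but-3-yn-1-ol | O[C@@H](c1cc(OC)c(OCc2ccccc2)c(OC)c1)[C@H](C#Cc1cc(OC)c(OCc2ccccc2)c(OC)c1)COCc1ccccc1
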